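## Structural features

The target is a single tetrahydrofuran ring (O1, C2, C3, C4, C5) with nothing fused to it. C2 and C5 each carry a 4-hydroxy-3,5-dimethoxyphenyl (syringyl) ring through a C–C single bond, and C3 and C4 each carry a hydroxymethyl group. C2, C3, C4 and C5 are four contiguous stereocentres, all-trans around the ring, (2R,3S,4S,5R). A C2 axis through O1 and the midpoint of C3–C4 makes the two halves equivalent, so only two stereocentres are independent. The fragile sites are the benzylic ether carbons C2 and C5, each para to a free phenol. Acid or phenoxide formation can open the C–O bond to a quinone methide, which scrambles C2/C5 and, once the hydroxymethyl groups are present, can be captured by the 1,4-related CH2OH to give an isomeric ring system. The same benzylic C–O bonds are open to hydrogenolysis and the electron-rich rings to oxidation. C3 and C4 cannot be corrected once set, so the real difficulty is the absolute configuration of the C3–C4 pair and its trans relationship to both aryl-bearing neighbours. The key step uses two features: C2–O1–C5 with its two aryl groups has the connectivity of a diaryl carbonyl ylide, and the trans C3–C4 unit with two carboxyl-level substituents is a fumarate.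

## Logic of the disconnections

**9 ⇒ 8.** The two aryl O–Si bonds are cut, so the phenols are unmasked last. A free 4-hydroxyaryl group cannot be carried through an oxirane, an ylide or a hydride reduction without quinone methide formation or reagent quenching. A benzyl ether was rejected as the mask for two reasons: it sits on the chromophore that must absorb the light in the key step and can undergo photochemical O–CH2 homolysis, and its hydrogenolysis would endanger the benzylic ring bonds C2–O1 and C5–O1. A triisopropylsilyl ether is inert to light, to low-valent titanium and to hydride. The demand on the forward step is a deprotection that is neither acidic nor reductive.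

**8 ⇒ 7.** The two CH2OH carbons are traced back to carboxylic esters; the bonds cut are the acyl C–O bonds to the auxiliary alcohol. The ester level makes the C3–C4 unit an electron-poor alkene and lets it carry removable chirality. The forward step must reduce two hindered esters faster than it enolises C3/C4 or expels O1 by β-elimination.

**7 ⇒ 4 + 5 (through 6).** C2–C3 and C4–C5 are cut. This one cut removes the ring, both skeletal C–C bonds and all four stereocentres, and it returns two symmetrical partners. The forward step has four demands: 6 must be generated in the presence of 5 without exciting 5; 6 must have the exo,endo geometry; the addition must be suprafacial on both partners; and one face of 5 must be selected.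

**4 ⇒ 3.** Both C–O bonds of the three-membered ring are cut, back to 3. The trans geometry is then inherited from the E-configured double bond, and the absolute configuration of 4 is irrelevant because 6 is achiral. The forward step needs a neutral, stereospecific oxygen-transfer reagent, since 4 is sensitive to acid.

**3 ⇒ 2 + 2.** The central C=C bond is cut into two identical aldehyde carbons. The symmetry of the target halves the problem, and one reductive carbonyl coupling replaces a multi-step benzylic activation. The forward step must give the E-isomer and spare the silyl ethers.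

**2 ⇒ 1.** The O–Si bond is cut, back to 1, which is commercial.

## Other disconnections considered

Alternative 1: The cut is C3–C4 together with O1–C2 and O1–C5. Forward, the chiral imide (S)-4-benzyl-3-[(E)-sinapoyl]oxazolidin-2-one A1 would be oxidised with FeCl3 in aqueous acetone. Two phenoxyl radicals derived from A1 would join at their β-carbons, and water would then bridge the two quinone methide termini of the dimer to give the all-trans bis-imide A2. Hydride reduction of A2 would give the target.
- In favour: no phenol protection is needed, the oxidation level is right from the start, and the syringyl rings of A1 have both ortho positions blocked, so β–β coupling has no β–aryl competitor. The way to A1 and on from A2 would be about three or four steps in all, which is better in step economy than the chosen plan. The final C2/C5 configuration of A2 would come from reversible water capture and should settle on the all-trans ring, which is equal to the chosen plan.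
- Against: the doubly oxidised dimer has other exits, namely intramolecular Friedel–Crafts closure onto a neighbouring aryl ring and tautomerisation at the acidic imide α-carbons, which erases C3/C4. The auxiliary of A1 must also bias a radical–radical coupling at carbons remote from its stereocentre, probably only if trivalent iron chelates the imide.
- Comparison: on structure, both plans deliver the tetrahydrofuran at the dicarbonyl level with the aryl groups in place. On mechanism, the chosen plan forms both C–C bonds in one concerted, orbital-symmetry-controlled event with defined relative configuration, whereas Alternative 1 forms three bonds stepwise with less predictable chemoselectivity. Both rest on an auxiliary whose facial bias is uncertain, and Alternative 1 is the shorter.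

Alternative 2: The cut is the two aryl–C bonds at C2 and C5. Forward, ZnBr2 would ionise in turn each anomeric sulfonyl group of (3S,4S)-3,4-bis(benzyloxymethyl)-2,5-bis(phenylsulfonyl)tetrahydrofuran A3. The aryl group of [4-(benzyloxy)-3,5-dimethoxyphenyl]magnesium bromide A4, passed on to zinc, would add to each oxocarbenium ion to give the tetra-benzyl ether A5.
- In favour: C3 and C4 of A3 would come from an enantiopure four-carbon building block, so their absolute configuration is secure before the key step. This is better than the chosen plan, where it rests on facial selectivity. Each aryl group of A4 should enter trans to its neighbouring substituent, and the two-directional design is equal in convergence.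
- Against: A3 needs a multi-step preparation. A3 can lose both sulfinate groups toward an aromatic furan, which destroys C3/C4. The first-formed benzylic ether is itself labile to the Lewis acid. Removing the four benzyl groups of A5 by hydrogenolysis puts the ring C–O bonds at risk.
- Comparison: on structure, A5 already has the hydroxymethyl oxidation level, which saves the ester reduction. On mechanism, it is a stepwise ionic substitution rather than a concerted cycloaddition. On step economy, the count would be clearly higher than in the chosen plan.

Alternative 3: The cut is O1–C2 and O1–C5. Forward, DDQ in wet solvent would oxidise both p-hydroxybenzyl CH2 groups of (2S,3S)-2,3-bis(4-hydroxy-3,5-dimethoxybenzyl)butane-1,4-diyl dipivalate A6 to quinone methides. Water would add at one, and the new hydroxyl would close on the other to give the dipivalate A7.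
- In favour: C3/C4 are fixed in the acyclic precursor A6 by well-established enolate chemistry, which is equal or better in stereochemical security. No photochemistry is needed. C2/C5 of A7 are set under thermodynamic control toward the all-trans ring, which is equal.
- Against: the first quinone methide can be attacked by the free ortho position of the other syringyl ring, a six-membered Friedel–Crafts closure that competes with intermolecular water. A7 still has oxidisable p-hydroxybenzylic C–H bonds, and free syringols are themselves oxidised by DDQ. A6 requires roughly six to eight steps.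
- Comparison: on structure, the chosen plan builds the ring and all four stereocentres at once from three-step material, whereas here the carbon skeleton is complete before the key step. On mechanism, the oxidative key step is the less chemoselective one, but it avoids any doubt about C3/C4. On step economy, Alternative 3 is the longer.

Key step: step 4

**Remarks and assumption**
- In diester 7 the ring carbons are (2R,3R,4R,5R). Reduction changes only the CIP ranking at C3 and C4, so the same spatial arrangement is (2R,3S,4S,5R) in 8 and 9.
- Assumption: the uncatalysed facial preference of 5 toward ylide 6 cannot be predicted with confidence. It is assumed to favour the (2R,3R,4R,5R)-adduct, or at least to leave it isolable, since the two all-trans adducts are diastereomers.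

## Route

Step 1
Reactants: 1 syringaldehyde (4-hydroxy-3,5-dimethoxybenzaldehyde)
Product: 2 3,5-dimethoxy-4-[(triisopropylsilyl)oxy]benzaldehyde
Conditions: TIPSCl, imidazole, DMF, 40 °C
Reagents that add atoms: chlorotriisopropylsilane, CC(C)[Si](Cl)(C(C)C)C(C)C
Why: Imidazole-mediated O-silylation of a phenol; the aldehyde is untouched, and the bulky silyl group is chosen to survive Lewis-acidic titanium, hydride and UV light later on.

Step 2
Reactants: 2 3,5-dimethoxy-4-[(triisopropylsilyl)oxy]benzaldehyde (two molecules)
Product: 3 (E)-1,2-bis{3,5-dimethoxy-4-[(triisopropylsilyl)oxy]phenyl}ethene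
Conditions: TiCl4, Zn dust, pyridine, THF, reflux
Reagents that add atoms: none
Why: McMurry reductive coupling: low-valent titanium dimerises the ketyl radicals and deoxygenates the resulting diolate on the metal, and aromatic aldehydes should give the E-stilbene, which is expected to crystallise; aryl silyl ethers belong to the groups tolerated by this reagent.

Step 3
Reactants: 3 (E)-1,2-bis{3,5-dimethoxy-4-[(triisopropylsilyl)oxy]phenyl}ethene
Product: 4 rac-trans-2,3-bis{3,5-dimethoxy-4-[(triisopropylsilyl)oxy]phenyl}oxirane
Conditions: DMDO (acetone solution), CH2Cl2, 0 °C; evaporation, Et3N-deactivated silica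
Reagents that add atoms: dimethyldioxirane, CC1(C)OO1
Why: Concerted, stereospecific syn oxygen transfer from the dioxirane turns the E-alkene into the trans-oxirane as a racemate, which is sufficient because these two stereocentres are erased in the next step. The reagent is neutral and leaves only acetone, so the acid-sensitive diaryloxirane meets no acid; the out-of-plane 4-silyloxy group flanked by two meta-methoxy groups makes the aryl ring only weakly donating, which should keep 4 isolable.

Step 4
Reactants: 4 rac-trans-2,3-bis{3,5-dimethoxy-4-[(triisopropylsilyl)oxy]phenyl}oxirane; 5 di-(−)-menthyl fumarate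
Product: 7 di-(−)-menthyl (2R,3R,4R,5R)-2,5-bis{3,5-dimethoxy-4-[(triisopropylsilyl)oxy]phenyl}tetrahydrofuran-3,4-dicarboxylate (all-trans), via exo-endo carbonyl ylide 6 (not isolated)
Conditions: hν (300 nm lamps, quartz tube), 5 (5 equiv), degassed MeCN, 0–20 °C, 0.01 M in 4, partial conversion
Reagents that add atoms: none
Why: Light absorbed by the trialkoxyaryl chromophore of 4 (the fumarate absorbs only at shorter wavelength, so it is neither excited nor isomerised to the maleate) opens the oxirane C–C bond in a four-electron disrotatory electrocyclic process, which turns the trans-oxirane into the exo,endo ylide 6; the two oxirane stereocentres vanish here, which is why racemic 4 suffices. Ground-state 6 then adds as a 4π dipole across the electron-poor E-alkene of 5 in a concerted suprafacial [π4s+π2s] cycloaddition, the closest known reaction type being the photolysis of 2,3-diaryloxiranes in the presence of fumaric or maleic esters to give 2,5-diaryltetrahydrofuran-3,4-dicarboxylates. The tetrahydrofuran ring is closed intermolecularly by this (3+2) union, C2–C3 and C4–C5 forming together, so no exo/endo ring-closure constraint applies. C2 and C5: the exo,endo geometry of 6, fixed by the orbital-symmetry-controlled opening, places the two aryl groups trans. C3 and C4: the E geometry of 5 is carried over by the suprafacial addition, so the esters are trans. C2/C3 and C4/C5: of the two possible orientations, the one in which each aryl group lies away from the ester on the neighbouring carbon avoids two aryl/ester eclipsing contacts and should lead to the all-trans ring. Absolute configuration: the two faces of C2-symmetric 5 are diastereotopic and are differentiated only by the (−)-menthyl groups, so the step needs face selectivity or, failing a strong bias, separation of the two all-trans diastereomers by chromatography or crystallisation, which the menthyl esters make possible. The silyl ethers are photostable at this wavelength, and irradiation is stopped short of full conversion so that 7, which carries the same chromophore, is not photolysed further.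

Step 5
Reactants: 7 di-(−)-menthyl (2R,3R,4R,5R)-2,5-bis{3,5-dimethoxy-4-[(triisopropylsilyl)oxy]phenyl}tetrahydrofuran-3,4-dicarboxylate
Product: 8 [(2R,3S,4S,5R)-2,5-bis{3,5-dimethoxy-4-[(triisopropylsilyl)oxy]phenyl}tetrahydrofuran-3,4-diyl]dimethanol
Conditions: LiAlH4 (excess), THF, 0 °C to rt; then H2O, aq. NaOH
Reagents that add atoms: none
Why: Hydride reduction of both esters to primary alcohols; the reaction occurs at the exocyclic carbonyl carbons, so no ring stereocentre is touched, the aryl silyl ethers and the ring ether are inert, and (−)-menthol is released for recovery.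

Step 6
Reactants: 8 [(2R,3S,4S,5R)-2,5-bis{3,5-dimethoxy-4-[(triisopropylsilyl)oxy]phenyl}tetrahydrofuran-3,4-diyl]dimethanol
Product: 9 [(2R,3S,4S,5R)-2,5-bis(4-hydroxy-3,5-dimethoxyphenyl)tetrahydrofuran-3,4-diyl]dimethanol (target, CNP0170897.1)
Conditions: Bu4NF, AcOH, THF, 0 °C
Reagents that add atoms: none
Why: Fluoride attacks silicon to give a pentacoordinate siliconate that releases the phenol; the acetic acid buffer delivers the neutral phenol and not the phenoxide, and the medium is neither acidic enough nor reducing, so the benzylic ethers at C2 and C5 and all four stereocentres should stay intact.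

## Compound list

1 | syringaldehyde (4-hydroxy-3,5-dimethoxybenzaldehyde) | COc1cc(C=O)cc(OC)c1O | starting material
2 | 3,5-dimethoxy-4-[(triisopropylsilyl)oxy]benzaldehyde | COc1cc(C=O)cc(OC)c1O[Si](C(C)C)(C(C)C)C(C)C | intermediate
3 | (E)-1,2-bis{3,5-dimethoxy-4-[(triisopropylsilyl)oxy]phenyl}ethene | COc1cc(/C=C/c2cc(OC)c(O[Si](C(C)C)(C(C)C)C(C)C)c(OC)c2)cc(OC)c1O[Si](C(C)C)(C(C)C)C(C)C | intermediate
4 | rac-trans-2,3-bis{3,5-dimethoxy-4-[(triisopropylsilyl)oxy]phenyl}oxirane (the 2S,3S enantiomer is drawn; the racemate is used) | COc1cc([C@@H]2O[C@H]2c2cc(OC)c(O[Si](C(C)C)(C(C)C)C(C)C)c(OC)c2)cc(OC)c1O[Si](C(C)C)(C(C)C)C(C)C | intermediate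
5 | di-(−)-menthyl fumarate, bis[(1R,2S,5R)-2-isopropyl-5-methylcyclohexyl] (E)-but-2-enedioate | O=C(/C=C/C(=O)O[C@@H]1C[C@H](C)CC[C@H]1C(C)C)O[C@@H]1C[C@H](C)CC[C@H]1C(C)C | starting material
6 | exo,endo (E,Z) carbonyl ylide, bis{3,5-dimethoxy-4-[(triisopropylsilyl)oxy]benzylidene}oxonium ylide, formed in the flask and not isolated (the SMILES fixes the exo aryl group at the formal double bond; the aryl group on the carbanionic carbon is endo) | COc1cc(/C=[O+]/[CH-]c2cc(OC)c(O[Si](C(C)C)(C(C)C)C(C)C)c(OC)c2)cc(OC)c1O[Si](C(C)C)(C(C)C)C(C)C | intermediate
7 | di-(−)-menthyl (2R,3R,4R,5R)-2,5-bis{3,5-dimethoxy-4-[(triisopropylsilyl)oxy]phenyl}tetrahydrofuran-3,4-dicarboxylate (all-trans) | COc1cc([C@@H]2O[C@@H](c3cc(OC)c(O[Si](C(C)C)(C(C)C)C(C)C)c(OC)c3)[C@H](C(=O)O[C@@H]3C[C@H](C)CC[C@H]3C(C)C)[C@H]2C(=O)O[C@@H]2C[C@H](C)CC[C@H]2C(C)C)cc(OC)c1O[Si](C(C)C)(C(C)C)C(C)C | intermediate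
8 | [(2R,3S,4S,5R)-2,5-bis{3,5-dimethoxy-4-[(triisopropylsilyl)oxy]phenyl}tetrahydrofuran-3,4-diyl]dimethanol | COc1cc([C@@H]2O[C@@H](c3cc(OC)c(O[Si](C(C)C)(C(C)C)C(C)C)c(OC)c3)[C@H](CO)[C@H]2CO)cc(OC)c1O[Si](C(C)C)(C(C)C)C(C)C | intermediate
9 | [(2R,3S,4S,5R)-2,5-bis(4-hydroxy-3,5-dimethoxyphenyl)tetrahydrofuran-3,4-diyl]dimethanol (all-trans) | COc1cc([C@@H]2O[C@@H](c3cc(OC)c(O)c(OC)c3)[C@H](CO)[C@H]2CO)cc(OC)c1O | target

## Step count and least certain steps

Total steps: 6. Longest linear sequence: 6 (1 → 2 → 3 → 4 → 7 → 8 → 9; 5 is purchased).

**Step 4 (key step).**
- What may go wrong: facial discrimination on the fumarate may be weak, because the menthyl stereocentres are several atoms from the reacting carbons and no Lewis acid can be used to fix the ester conformation without destroying the oxirane. The excited oxirane may also be lost by fragmentation to an aryl carbene and aldehyde, or by C–O cleavage and rearrangement, before the ylide is captured. Weak absorption near 300 nm may require long irradiation, with secondary photolysis of the adduct.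
- Fallback: this sets out from 4 and returns at 8. The dipolarophile is changed to N,N'-fumaroylbis[(2S)-bornane-10,2-sultam] F1, made from the commercial sultam, NaH and fumaroyl chloride. The rigid N-acyl sultam units of F1 shield one alkene face without a Lewis acid, and F1 is more electron-poor than 5, so it should capture the ylide faster. Irradiation of 4 with F1 under the same conditions should give the all-trans 2,5-diaryltetrahydrofuran-3,4-dicarbonyl bis-sultam F2. LiAlH4 in THF would reduce F2 directly to 8 with release of the sultam. The enantiomeric sultam would be taken if the facial sense required it.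
- Minor C2/C5 epimers of 7 would not be discarded; they would be passed through the step 6 fallback, where they can be equilibrated.

**Step 3.**
- What may go wrong: the electron-rich diaryloxirane may open and undergo 1,2-aryl shift (Meinwald-type rearrangement) on concentration or on silica, and the oxidant may attack the electron-rich rings.
- Fallback: this sets out from 2 and returns at 4, bypassing step 2 as well, and forms the oxirane under basic conditions only. NaBH4 in MeOH would reduce part of 2 to {3,5-dimethoxy-4-[(triisopropylsilyl)oxy]phenyl}methanol F3. PBr3 in Et2O at 0 °C would convert F3 into 3,5-dimethoxy-4-[(triisopropylsilyl)oxy]benzyl bromide F4. Tetrahydrothiophene in acetone would alkylate on sulfur with F4 to give 1-{3,5-dimethoxy-4-[(triisopropylsilyl)oxy]benzyl}tetrahydrothiophenium bromide F5. Deprotonation of F5 with KOt-Bu in THF at −40 °C in the presence of a second portion of 2 should give trans-oxirane 4 by the sulfonium ylide epoxidation, in which reversible betaine formation favours the trans isomer.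

**Step 2.**
- What may go wrong: the Lewis-acidic titanium and zinc chlorides may cleave the silyl ether at reflux, or the coupling may stop at the diolate stage.
- Fallback: this sets out from 2 and returns at 3. Wittig methylenation of 2 (MePPh3Br, KOt-Bu, THF) would give 3,5-dimethoxy-4-[(triisopropylsilyl)oxy]styrene F6. Self-metathesis of F6 with the second-generation Grubbs catalyst RuCl2(=CHPh)(H2IMes)(PCy3) in CH2Cl2 at 40 °C, with loss of ethylene, should give the E-stilbene 3.

**Step 6.**
- What may go wrong: if the phenol is liberated as a phenoxide, the benzylic ring C–O bond may open to a quinone methide. This would epimerise C2/C5 or allow capture by the 1,4-related hydroxymethyl group, leading to a rearranged ring system. The polar tetrol may also be hard to free from ammonium salts.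
- Fallback: this sets out from 7 and returns at 9, reversing the order of the last two operations. Bu4NF/AcOH in THF applied to 7 would give di-(−)-menthyl (2R,3R,4R,5R)-2,5-bis(4-hydroxy-3,5-dimethoxyphenyl)tetrahydrofuran-3,4-dicarboxylate F7. F7 has no hydroxymethyl group that could intercept a quinone methide. At this stage a catalytic acid (TsOH, CH2Cl2) could equilibrate any C2/C5 epimers of F7 toward the all-trans ring. LiAlH4 (excess, to allow for the two phenols) in THF would then reduce F7 directly to 9.

## Further compounds

F1 | step 4 | N,N'-fumaroylbis[(2S)-bornane-10,2-sultam] | O=C(/C=C/C(=O)N1[C@H]2C[C@@H]3CC[C@@]2(CS1(=O)=O)C3(C)C)N1[C@H]2C[C@@H]3CC[C@@]2(CS1(=O)=O)C3(C)C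
F2 | step 4 | all-trans (2R,3R,4R,5R)-2,5-bis{3,5-dimethoxy-4-[(triisopropylsilyl)oxy]phenyl}tetrahydrofuran-3,4-dicarbonyl bis[(2S)-bornane-10,2-sultam] | COc1cc([C@@H]2O[C@@H](c3cc(OC)c(O[Si](C(C)C)(C(C)C)C(C)C)c(OC)c3)[C@H](C(=O)N3[C@H]4C[C@@H]5CC[C@@]4(CS3(=O)=O)C5(C)C)[C@H]2C(=O)N2[C@H]3C[C@@H]4CC[C@@]3(CS2(=O)=O)C4(C)C)cc(OC)c1O[Si](C(C)C)(C(C)C)C(C)C
F3 | step 3 | {3,5-dimethoxy-4-[(triisopropylsilyl)oxy]phenyl}methanol | COc1cc(CO)cc(OC)c1O[Si](C(C)C)(C(C)C)C(C)C
F4 | step 3 | 3,5-dimethoxy-4-[(triisopropylsilyl)oxy]benzyl bromide | COc1cc(CBr)cc(OC)c1O[Si](C(C)C)(C(C)C)C(C)C
F5 | step 3 | 1-{3,5-dimethoxy-4-[(triisopropylsilyl)oxy]benzyl}tetrahydrothiophenium bromide | COc1cc(C[S+]2CCCC2)cc(OC)c1O[Si](C(C)C)(C(C)C)C(C)C.[Br-]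
F6 | step 2 | 3,5-dimethoxy-4-[(triisopropylsilyl)oxy]styrene | COc1cc(C=C)cc(OC)c1O[Si](C(C)C)(C(C)C)C(C)C
F7 | step 6 | di-(−)-menthyl (2R,3R,4R,5R)-2,5-bis(4-hydroxy-3,5-dimethoxyphenyl)tetrahydrofuran-3,4-dicarboxylate | COc1cc([C@@H]2O[C@@H](c3cc(OC)c(O)c(OC)c3)[C@H](C(=O)O[C@@H]3C[C@H](C)CC[C@H]3C(C)C)[C@H]2C(=O)O[C@@H]2C[C@H](C)CC[C@H]2C(C)C)cc(OC)c1O
A1 | alternative 1 | (S)-4-benzyl-3-[(E)-3-(4-hydroxy-3,5-dimethoxyphenyl)prop-2-enoyl]oxazolidin-2-one | COc1cc(/C=C/C(=O)N2[C@@H](Cc3ccccc3)COC2=O)cc(OC)c1O
A2 | alternative 1 | all-trans-2,5-bis(4-hydroxy-3,5-dimethoxyphenyl)tetrahydrofuran-3,4-dicarbonyl bis[(S)-4-benzyloxazolidin-2-one] | COc1cc([C@@H]2O[C@@H](c3cc(OC)c(O)c(OC)c3)[C@H](C(=O)N3[C@@H](Cc4ccccc4)COC3=O)[C@H]2C(=O)N2[C@@H](Cc3ccccc3)COC2=O)cc(OC)c1O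
A3 | alternative 2 | (3S,4S)-3,4-bis(benzyloxymethyl)-2,5-bis(phenylsulfonyl)tetrahydrofuran (anomeric centres unspecified) | O=S(=O)(c1ccccc1)C1OC(S(=O)(=O)c2ccccc2)[C@H](COCc2ccccc2)[C@H]1COCc1ccccc1
A4 | alternative 2 | [4-(benzyloxy)-3,5-dimethoxyphenyl]magnesium bromide | COc1cc([Mg]Br)cc(OC)c1OCc1ccccc1
A5 | alternative 2 | all-trans-2,5-bis[4-(benzyloxy)-3,5-dimethoxyphenyl]-3,4-bis(benzyloxymethyl)tetrahydrofuran | COc1cc([C@@H]2O[C@@H](c3cc(OC)c(OCc4ccccc4)c(OC)c3)[C@H](COCc3ccccc3)[C@H]2COCc2ccccc2)cc(OC)c1OCc1ccccc1
A6 | alternative 3 | (2S,3S)-2,3-bis(4-hydroxy-3,5-dimethoxybenzyl)butane-1,4-diyl bis(2,2-dimethylpropanoate) | COc1cc(C[C@H](COC(=O)C(C)(C)C)[C@@H](COC(=O)C(C)(C)C)Cc2cc(OC)c(O)c(OC)c2)cc(OC)c1O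
A7 | alternative 3 | all-trans-2,5-bis(4-hydroxy-3,5-dimethoxyphenyl)tetrahydrofuran-3,4-diyldimethyl bis(2,2-dimethylpropanoate) | COc1cc([C@@H]2O[C@@H](c3cc(OC)c(O)c(OC)c3)[C@H](COC(=O)C(C)(C)C)[C@H]2COC(=O)C(C)(C)C)cc(OC)c1O
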